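## Structural features

The target is a trans-fused decalin (ring A: C1–C5 and C10; ring B: C5–C10) joined at C9 through the C11–C12 ethylene tether to a separate γ-lactone ring (C13, C14, C15, O, C16) that carries a tertiary hydroxyl at C13. Ring A is saturated and holds the gem-dimethyl carbon C4 beside the ring-fusion methine C5 and the quaternary, methyl-bearing C10. Ring B holds the whole oxidation pattern: a tetrasubstituted enone (C7=O, C8(CH3)=C9) flanked by the axial 6β-hydroxyl. Three stereocentres are contiguous (C10, C5, C6: 10β-methyl, 5α-H, 6β-OH). The fourth, C13 (S), is insulated from them by two CH2 groups and cannot be controlled by the decalin. The fragile groups are the α-ketol (C6 can epimerise to the equatorial alcohol or be oxidised to the diosphenol), the tertiary β-hydroxy lactone (opened by base, dehydrated by strong acid) and the enone. The real difficulties are the quaternary C10 wedged between C1, C5 and C9, the 6β-oxygen syn-axial to two methyl groups, and C13, whose two carbon arms (C12–C11 and C14–C15) are both two-carbon units that differ only beyond the second atom. The key step exploits the fact that the array C4(CH3)2–C5(H)–C10 maps onto the isopropenyl carbon, the stereocentre and the α′ carbon of (R)-carvone, whose enone already contains C9, C8 with its methyl group, and C7; only the C1–C2–C3 bridge and the C3–C4 bond of ring A are missing.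

## Logic of the disconnections

32 ⇒ 30 (through 31). The lactone C15–O bond and the three protecting O–C/O–Si bonds are cut. One mild acid treatment then finishes the synthesis. The forward step must be gentle enough not to dehydrate C13–OH or epimerise C6.

30 ⇒ 29 ⇒ 27 (through 28). The C15 carboxyl is traced back to a terminal alkene with one extra carbon. An alkene survives organolithium and chromium chemistry, which no carboxyl derivative would. The demand is that the monosubstituted alkene be cleaved in the presence of the tetrasubstituted enone alkene.

27 ⇒ 26. The enone C7=O/C8=C9 is transposed back to a C9 tertiary allylic alcohol with a C7=C8 bond. This converts the C9–C11 bond into a carbonyl-addition bond. The forward oxidation must not touch C6–O, so that oxygen is silylated.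

26 ⇒ 15 + 23 (through 24 and 25). The C9–C11 bond is cut, which gives a convergent union of the complete decalin with the complete, enantiopure C11–C16 chain. The carbonyl of 15 is neopentylic and has an acidic γ-hydrogen, so the nucleophile must be very nucleophilic and weakly basic.

23 ⇒ 22 ⇒ 21 ⇒ 20 ⇒ 17 + 18 (through 19) ⇒ 16. The C13–C14 bond is cut next to the carbinol carbon, so that C13 comes from a hydroxy acid by alkylation with retention. The choice of enantiomer of 16 follows from which arm is introduced:
- If the introduced three-carbon unit is the latent C14–C15 carboxyl and the existing CH2CO2H arm becomes C12–C11, 16 must be the (R)-acid. This gives 23 in five steps.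
- The (S)-acid would require the introduced arm to become C11–C12 (cleavage, reduction, iodination) and the acid arm to be carried as a protected alcohol. That costs two more steps, and so it was not chosen.

15 ⇒ 14 ⇒ 13 ⇒ 12. The C6–O bond is removed. C6 is the γ-position of the enone of 12, so it can be oxidised directly to the ketone. The 6β configuration is then set by hydride delivery to the open α face. The forward reduction must also choose C6=O over C9=O.

12 ⇒ 11 ⇒ 10 ⇒ 9. A C1 oxygen is added retrosynthetically, because the ring-closing step needs a carbonyl at C1 as the activating group of the radical acceptor. The demand is to remove a saturated ketone beside an enone.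

9 ⇒ 8. The C3–C4 bond of ring A is cut, which leaves a monocyclic triene-dione. The forward step must create the fully substituted C4 next to C5 and close a six-membered ring regioselectively. Both stereocentres of the ring fusion are already present in 8.

8 ⇒ 7 ⇒ 4 + 5 (through 6). The C1–C10 bond is cut as an aldol bond, followed by adjustment of the oxidation level. The forward step must deliver the C3 unit trans to the isopropenyl group, which fixes C10.

4 ⇒ 1 + 2 (through 3). The C10–C20 bond is cut as an enolate methylation. Its stereochemical outcome does not matter, because the centre is planarised again before C10 is finally set.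

## Other disconnections considered

Alternative 1: The cut removes the lactone carbonyl (bonds C14–C15 and C15–O), which leaves the 3,3-disubstituted oxetane A2 in which C13 is not yet a stereocentre. In the forward step the ion pair [(salen)Cr(THF)2][Co(CO)4] under CO would activate the oxetane oxygen at the chromium cation; the cobaltate would open one CH2–O bond, CO would insert, and the alkoxide would close on the acyl to give the bis-silyl ether A1.
- In favour: the side chain becomes achiral and short (from oxetan-3-one A3). No oxidation-level changes are needed at the end. Carbonylative ring expansion of simple oxetanes to γ-lactones is an established reaction type. On step count this alternative is the better one, by two to three steps.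
- Against: a version that selects between the two enantiotopic CH2–O bonds of such an oxetane is not established and would have to be invented. The attacked CH2 is neopentyl-like (next to the fully substituted C13). The decalin stereocentres are too far away to help, so any leakage gives the C13 epimer, which is hard to separate. The Lewis acid may also strip or shift the tertiary silyl ether or bind the enone.
- Comparison: structurally the alternative says nothing about the decalin, where it is the equal of the chosen plan because it could use the same ring-A closure. Mechanistically the chosen plan fixes C13 from the chiral pool before the union, which is secure and was judged worth the extra steps.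

Alternative 2: The cut removes C4–C5, C9–C10 and C8–O at once, back to the acyclic (5E,9E)-farnesylacetone A5. In the forward step a SnCl4-activated chiral BINOL monoether would protonate C3; a chair–chair cascade and capture of the C8 cation by the ketone oxygen would give sclareol oxide A4.
- In favour: both carbocycles, the trans ring fusion and the gem-dimethyl carbon arise in one operation from a cheap achiral chain. On ring construction this alternative is the better one.
- Against: the functional-group pattern of A4 does not match the target.
  - C8 and C9 are made as stereocentres and then must be erased to C8=C9.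
  - C6 and C7 are unfunctionalised CH2 groups.
  - C13 is an enol-ether carbon bearing C16 as a methyl group, and C14 and C15 are absent. The hydroxy lactone and its C13 configuration would have to be built late on a methyl ketone with no control element.
  - The cyclisation needs a stoichiometric chiral acid, and its enantioselectivity is reagent-controlled.
- Comparison: the alternative wins on the step count for the bicycle, but loses more than it gains in oxidations and side-chain construction. The chosen plan starts with the ring-B enone and the C5 configuration already in hand.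

Alternative 3: The cut is the C5=C6 bond, back to the side-chain diketone A7, itself from 2,2,6-trimethylcyclohexanone A8 by an enantioselective α-alkylation that sets C10. In the forward step base would form the C6 enolate of the α-alkoxy ketone, which would add to the ring carbonyl C5 and dehydrate to the octalenone A6.
- In favour: only classical polar chemistry is used. Oxygen at C6 and the carbonyl at C7 arrive in their final positions without allylic oxidation or transposition. On the C6/C7 oxidation pattern this alternative is the better one, and in rings formed by the key step (one) it is the equal of the chosen plan.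
- Against: the electrophile is a ketone flanked by two quaternary carbons, so the aldol equilibrium and rate are unfavourable. After ring closure the plan still needs:
  - saturation of a tetrasubstituted enol-ether alkene to set 5α-H and 6β-O;
  - introduction of the C8 methyl group and of C8=C9 unsaturation;
  - attachment of the side chain at the neopentylic C9 of a ring that offers no handle there.
  
  In addition, C10 rests on a catalytic asymmetric alkylation and not on the chiral pool.
- Comparison: mechanistically the closure is simpler than a radical cyclisation, but sterically less credible. In step economy the long way from A6 to the target outweighs the early advantage.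

Key step: step 4

Remark: carbinol centres that are erased later (the side-chain carbinol of 7, C1 of 10 and 11, C9 of 26, the CH(OH) of 28) are expected as epimer mixtures and are drawn without configuration; both epimers converge.

## Route

Step 1
Reactants: 1 (R)-(−)-carvone; 2 iodomethane
Product: 4 (5R,6S)-6-methylcarvone (methyl trans to isopropenyl), via lithium dienolate 3 (not isolated)
Conditions: LiN(i-Pr)2, THF, −78 °C; MeI, −78 → 0 °C
Reagents that add atoms: iodomethane (2), CI
Why: Kinetic deprotonation at the α′ CH2 gives the cross-conjugated lithium dienolate, which is C-methylated mainly anti to the isopropenyl group (enolate alkylation); the new centre is planarised again in step 2, so its ratio is immaterial.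

Step 2
Reactants: 4 (5R,6S)-6-methylcarvone; 5 acrolein
Product: 7 6-(1-hydroxyprop-2-en-1-yl)-6-methylcarvone (hydroxyallyl trans and methyl cis to isopropenyl; carbinol epimers), via lithium enolate 6 (not isolated)
Conditions: LiN(i-Pr)2, THF, −78 → −20 °C, then −78 °C; acrolein, −78 °C; AcOH quench at −78 °C
Reagents that add atoms: acrolein (5), C=CC=O
Why: The α′ methine is the only kinetically acidic site, and the tetrasubstituted enolate is shielded on one face by the neighbouring isopropenyl group, so the aldehyde carbonyl of acrolein adds 1,2 on the opposite face (aldol addition). This places the new C1–C10 bond trans to isopropenyl and the methyl group cis to it, which is the C10 configuration of the target; the cold acidic quench prevents retro-aldol.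

Step 3
Reactants: 7 6-(1-hydroxyprop-2-en-1-yl)-6-methylcarvone
Product: 8 6-acryloyl-6-methylcarvone (acyl trans and methyl cis to isopropenyl)
Conditions: Dess–Martin periodinane, CH2Cl2, 0 °C → rt
Reagents that add atoms: none
Why: Dess–Martin oxidation of the secondary allylic alcohol is neutral, so the β-hydroxy ketone does not undergo retro-aldol and the vinyl ketone is not exposed to nucleophiles; the quaternary centre cannot epimerise.

Step 4
Reactants: 8 6-acryloyl-6-methylcarvone
Product: 9 trans-fused 4,4,8,10-tetramethyldecal-7-ene-1,9-dione (5α-H and 10β-CH3; target numbering)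
Conditions: Fe(acac)3 (30 mol %), PhSiH3 (2.5 equiv), EtOH/(CH2OH)2 5:1, 0.02 M, 60 °C
Reagents that add atoms: none
Why: Trivalent iron acetylacetonate and phenylsilane in ethanol form an iron hydride that transfers a hydrogen atom to the terminal CH2 of the electron-rich 1,1-disubstituted isopropenyl alkene, giving the tertiary C4 radical and divalent iron; the acryloyl and ring-enone alkenes are electron-poor and are poor hydrogen-atom acceptors, which secures the chemoselectivity. The nucleophilic tertiary radical adds to the unsubstituted β-carbon C3 of the acryloyl group and closes ring A in the 6-endo-trig mode, forming C3–C4; 5-exo attack at C2 is polarity-mismatched and would leave a primary radical, and the sp2 carbonyl carbon in the tether further favours the endo mode. The α-keto radical at C2 is then reduced by divalent iron to the enolate and protonated by ethanol, which returns trivalent iron. The closest known reaction type is the metal-hydride hydrogen-atom-transfer reductive olefin coupling, an intramolecular Giese-type addition of an alkene-derived radical to an enone. No stereocentre is created, since C4 carries two methyl groups and C2 and C3 are CH2. The trans ring fusion is dictated by the trans, diequatorial C5 and C10 substituents already fixed in 8. High dilution is needed to suppress intermolecular addition to the vinyl ketone.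

Step 5
Reactants: 9 4,4,8,10-tetramethyldecal-7-ene-1,9-dione
Product: 10 1-hydroxy-4,4,8,10-tetramethyldecal-7-en-9-one (C1 epimers)
Conditions: NaBH4, MeOH/CH2Cl2 1:1, −78 → −40 °C
Reagents that add atoms: none
Why: Borohydride reduces the saturated C1 ketone much faster than the conjugated C9 carbonyl, which is flanked by the quaternary C10 and the methylated C8 (chemoselective carbonyl reduction); the C1 configuration is irrelevant.

Step 6
Reactants: 10 1-hydroxy-4,4,8,10-tetramethyldecal-7-en-9-one
Product: 11 O-(C1) imidazole-1-carbothioate of 10
Conditions: 1,1'-thiocarbonyldiimidazole, DMAP (cat.), ClCH2CH2Cl, 70 °C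
Reagents that add atoms: 1,1'-thiocarbonyldiimidazole, S=C(n1ccnc1)n1ccnc1
Why: Thioacylation of the hindered secondary alcohol runs without strong base, so the β-hydroxy ketone cannot undergo retro-aldol; it prepares the Barton–McCombie deoxygenation.

Step 7
Reactants: 11 O-(C1) imidazole-1-carbothioate
Product: 12 4,4,8,10-tetramethyldecal-7-en-9-one (5α-H and 10β-CH3)
Conditions: Bu3SnH (0.3 M), AIBN (cat.), toluene, 100 °C
Reagents that add atoms: none
Why: Barton–McCombie deoxygenation: the stannyl radical adds to C=S, the C1–O bond fragments and the secondary C1 radical is quenched by Bu3SnH. A high stannane concentration keeps hydrogen transfer faster than a 1,2-acyl shift towards the C9 carbonyl.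

Step 8
Reactants: 12 4,4,8,10-tetramethyldecal-7-en-9-one
Product: 13 4,4,8,10-tetramethyldecal-7-ene-6,9-dione
Conditions: Pd(OH)2/C (5 mol %), t-BuOOH, K2CO3, CH2Cl2, 4 °C → rt
Reagents that add atoms: tert-butyl hydroperoxide, CC(C)(C)OO
Why: tert-Butylperoxyl radicals abstract the γ-hydrogen of the enone; C6–H is the only C–H whose radical is conjugated through C7=C8 with the C9 carbonyl, and the resulting allylic peroxide collapses to the ketone (γ-oxidation of an enone to an ene-1,4-dione). C5 stays 5α-H because the trans fusion is the stable one.

Step 9
Reactants: 13 4,4,8,10-tetramethyldecal-7-ene-6,9-dione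
Product: 14 6β-hydroxy-4,4,8,10-tetramethyldecal-7-en-9-one
Conditions: NaBH4, CeCl3·7H2O, MeOH, −78 °C
Reagents that add atoms: none
Why: Luche reduction: as in 2,6,6-trimethylcyclohex-2-ene-1,4-dione, the carbonyl beside a vinylic CH (C6) is reduced in preference to the one between a quaternary carbon and a methylated alkene carbon (C9). Hydride attacks C6 from the α face because the β face is closed by the syn-axial C10 and 4β methyl groups, which sets the axial 6β-alcohol.

Step 10
Reactants: 14 6β-hydroxy-4,4,8,10-tetramethyldecal-7-en-9-one
Product: 15 6β-(triethylsilyloxy)-4,4,8,10-tetramethyldecal-7-en-9-one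
Conditions: Et3SiOTf, 2,6-lutidine, CH2Cl2, −78 → 0 °C
Reagents that add atoms: triethylsilyl trifluoromethanesulfonate, CC[Si](CC)(CC)OS(=O)(=O)C(F)(F)F
Why: The silyl triflate with a hindered pyridine base overcomes the 1,3-diaxial shielding of the 6β-hydroxyl. The silyl ether blocks oxidation of this alcohol in step 17 and falls off in the final acid step.

Step 11
Reactants: 16 (R)-malic acid
Product: 17 2-[(2R,4R)-2-tert-butyl-5-oxo-1,3-dioxolan-4-yl]acetic acid (cis)
Conditions: t-BuCHO, TsOH (cat.), H2SO4 (cat.), pentane, reflux with water separator; crystallisation of the cis isomer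
Reagents that add atoms: pivalaldehyde, CC(C)(C)C=O
Why: Acid-catalysed acetalisation of the α-hydroxy acid unit gives the crystalline cis-dioxolanone, which stores the configuration of the carbinol carbon in the acetal centre (self-regeneration of stereocentres).

Step 12
Reactants: 17 2-[(2R,4R)-2-tert-butyl-5-oxo-1,3-dioxolan-4-yl]acetic acid; 18 allyl bromide
Product: 20 2-[(2R,4R)-4-allyl-2-tert-butyl-5-oxo-1,3-dioxolan-4-yl]acetic acid, via dilithium enolate carboxylate 19 (not isolated)
Conditions: LiN(SiMe3)2 (2.2 equiv), THF, −78 °C; allyl bromide, −78 → −20 °C; 1 M HCl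
Reagents that add atoms: allyl bromide (18), C=CCBr
Why: Two equivalents of base give the carboxylate-enolate, which is alkylated at the ring carbon on the face opposite to the tert-butyl group, that is with overall retention at the former carbinol carbon (diastereoselective enolate alkylation). This sets C13; the allyl group is the latent C14–C15 unit.

Step 13
Reactants: 20 2-[(2R,4R)-4-allyl-2-tert-butyl-5-oxo-1,3-dioxolan-4-yl]acetic acid
Product: 21 (3R)-3-(hydroxymethyl)hex-5-ene-1,3-diol
Conditions: LiAlH4, THF, 0 °C → reflux
Reagents that add atoms: none
Why: LiAlH4 reduces the acid and the acylal ester to primary alcohols (C11 and C16) and releases the auxiliary as neopentyl alcohol; the quaternary carbinol centre is not touched.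

Step 14
Reactants: 21 (3R)-3-(hydroxymethyl)hex-5-ene-1,3-diol
Product: 22 2-[(4R)-4-allyl-2,2-dimethyl-1,3-dioxolan-4-yl]ethanol
Conditions: Me2C(OMe)2, TsOH·H2O (cat.), acetone, rt
Reagents that add atoms: 2,2-dimethoxypropane, COC(C)(C)OC
Why: Under thermodynamic control the acetonide forms on the 1,2-diol as the five-membered dioxolane, because the six-membered isomer would hold an axial substituent syn to an acetal methyl group. The primary alcohol of the two-carbon arm stays free.

Step 15
Reactants: 22 2-[(4R)-4-allyl-2,2-dimethyl-1,3-dioxolan-4-yl]ethanol
Product: 23 (4R)-4-allyl-4-(2-iodoethyl)-2,2-dimethyl-1,3-dioxolane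
Conditions: I2, PPh3, imidazole, CH2Cl2, 0 °C → rt
Reagents that add atoms: iodine, [I][I]
Why: Appel-type iodination of the primary alcohol under imidazole buffering leaves the acetonide and the alkene intact.

Step 16
Reactants: 23 (4R)-4-allyl-4-(2-iodoethyl)-2,2-dimethyl-1,3-dioxolane; 15 6β-(triethylsilyloxy)-4,4,8,10-tetramethyldecal-7-en-9-one
Product: 26 9-hydroxy-6β-(triethylsilyloxy)-4,4,8,10-tetramethyl-9-{2-[(4S)-4-allyl-2,2-dimethyl-1,3-dioxolan-4-yl]ethyl}decal-7-ene (C9 epimers), via alkyllithium 24 (not isolated), via alkylcerium dichloride 25 (not isolated)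
Conditions: 23, t-BuLi (2.1 equiv), Et2O/pentane, −78 °C; CeCl3 (anhydrous), THF, −78 °C; 15, −78 → −40 °C; aq. NH4Cl
Reagents that add atoms: none
Why: Iodine–lithium exchange at −78 °C is faster than 5-exo carbolithiation of the remote alkene. Transmetalation to trivalent cerium gives a strongly nucleophilic, weakly basic reagent that adds 1,2 to the hindered enone instead of removing the γ-hydrogen at C6 (organocerium carbonyl addition). The C9 configuration is erased in step 17.

Step 17
Reactants: 26 C9 tertiary allylic alcohol
Product: 27 6β-(triethylsilyloxy)-4,4,8,10-tetramethyl-9-{2-[(4S)-4-allyl-2,2-dimethyl-1,3-dioxolan-4-yl]ethyl}decal-8-en-7-one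
Conditions: pyridinium chlorochromate [C5H5NH][CrO3Cl], NaOAc, 4 Å molecular sieves, CH2Cl2, rt
Reagents that add atoms: pyridinium chlorochromate, [O-][Cr](=O)(=O)Cl.c1cc[nH+]cc1
Why: Dauben-type oxidative 1,3-transposition: the tertiary allylic chromate ester rearranges by [3,3] shift to the C7 chromate, which is oxidised to the ketone, so the tetrasubstituted C8=C9 enone forms with its carbonyl oxygen coming from the chromium reagent. The silyl ether protects C6; the acetonide and terminal alkene are inert under the buffered conditions.

Step 18
Reactants: 27 decal-8-en-7-one with allyl-dioxolane side chain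
Product: 29 as 27 with a 2-oxoethyl group in place of allyl (C15 aldehyde), via vicinal diol 28 (not isolated)
Conditions: OsO4 (2 mol %), NaIO4, 2,6-lutidine, dioxane/H2O 3:1, rt
Reagents that add atoms: osmium tetroxide, O=[Os](=O)(=O)=O; sodium periodate, [Na+].[O-]I(=O)(=O)=O
Why: Lemieux–Johnson cleavage: OsO4 dihydroxylates the electron-rich monosubstituted alkene far faster than the tetrasubstituted, electron-poor enone alkene, and periodate cleaves the diol to the C15 aldehyde with loss of formaldehyde.

Step 19
Reactants: 29 C15 aldehyde
Product: 30 as 27 with a carboxymethyl group in place of allyl (C15 acid)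
Conditions: NaClO2, NaH2PO4, 2-methyl-2-butene, t-BuOH/H2O, 0 °C → rt
Reagents that add atoms: sodium chlorite, [Na+].[O-]Cl=O
Why: Pinnick oxidation converts the aldehyde to the acid at about pH 4 without touching the enone, silyl ether or acetonide; the alkene additive scavenges hypochlorous acid.

Step 20
Reactants: 30 C15 acid
Product: 32 CNP0324736.2 (6β,13S)-6,13-dihydroxy-7-oxolabd-8-en-15,16-olide, via trihydroxy acid 31 (not isolated)
Conditions: 1 M HCl, THF/H2O, rt
Reagents that add atoms: none
Why: Aqueous acid hydrolyses the acetonide and the silyl ether, and the freed C16 hydroxyl closes the five-membered lactone on the C15 acid (acid-catalysed lactonisation). Room temperature avoids dehydration at C13 and enolisation towards C6, so all four stereocentres are kept.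

## Compound list

1 | (R)-(−)-carvone | CC1=CC[C@H](CC1=O)C(C)=C | starting material
2 | iodomethane | CI | starting material
3 | lithium cross-conjugated dienolate of 1 (O–Li on C1, C1=C6 and C2=C3) | CC1=CC[C@@H](C(C)=C)C=C1O[Li] | intermediate (not isolated)
4 | (5R,6S)-6-methylcarvone, methyl trans to isopropenyl | CC1=CC[C@@H](C(C)=C)[C@H](C)C1=O | intermediate
5 | acrolein | C=CC=O | starting material
6 | lithium enolate of 4 (O–Li on C1, C1=C6) | CC1=CC[C@@H](C(C)=C)C(C)=C1O[Li] | intermediate (not isolated)
7 | 6-(1-hydroxyprop-2-en-1-yl)-6-methylcarvone, hydroxyallyl trans and methyl cis to isopropenyl, carbinol epimers | CC1=CC[C@@H](C(C)=C)[C@](C)(C(O)C=C)C1=O | intermediate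
8 | 6-acryloyl-6-methylcarvone, acyl trans and methyl cis to isopropenyl | CC1=CC[C@@H](C(C)=C)[C@](C)(C(=O)C=C)C1=O | intermediate
9 | trans-fused 4,4,8,10-tetramethyldecal-7-ene-1,9-dione (5α-H, 10β-CH3) | CC1=CC[C@H]2C(C)(C)CCC(=O)[C@]2(C)C1=O | intermediate
10 | 1-hydroxy-4,4,8,10-tetramethyldecal-7-en-9-one, C1 epimers | CC1=CC[C@H]2C(C)(C)CCC(O)[C@]2(C)C1=O | intermediate
11 | O-(C1) imidazole-1-carbothioate of 10 | CC1=CC[C@H]2C(C)(C)CCC(OC(=S)n3ccnc3)[C@]2(C)C1=O | intermediate
12 | 4,4,8,10-tetramethyldecal-7-en-9-one (5α-H, 10β-CH3) | CC1=CC[C@H]2C(C)(C)CCC[C@]2(C)C1=O | intermediate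
13 | 4,4,8,10-tetramethyldecal-7-ene-6,9-dione | CC1=CC(=O)[C@H]2C(C)(C)CCC[C@]2(C)C1=O | intermediate
14 | 6β-hydroxy-4,4,8,10-tetramethyldecal-7-en-9-one | CC1=C[C@@H](O)[C@H]2C(C)(C)CCC[C@]2(C)C1=O | intermediate
15 | 6β-(triethylsilyloxy)-4,4,8,10-tetramethyldecal-7-en-9-one | CC1=C[C@@H](O[Si](CC)(CC)CC)[C@H]2C(C)(C)CCC[C@]2(C)C1=O | intermediate
16 | (R)-malic acid | OC(=O)C[C@@H](O)C(O)=O | starting material
17 | 2-[(2R,4R)-2-tert-butyl-5-oxo-1,3-dioxolan-4-yl]acetic acid (cis) | OC(=O)C[C@H]1O[C@@H](C(C)(C)C)OC1=O | intermediate
18 | allyl bromide | C=CCBr | starting material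
19 | dilithium enolate carboxylate of 17 | [Li]OC(=O)CC1=C(O[Li])O[C@H](C(C)(C)C)O1 | intermediate (not isolated)
20 | 2-[(2R,4R)-4-allyl-2-tert-butyl-5-oxo-1,3-dioxolan-4-yl]acetic acid (allyl trans to tert-butyl) | OC(=O)C[C@@]1(CC=C)O[C@@H](C(C)(C)C)OC1=O | intermediate
21 | (3R)-3-(hydroxymethyl)hex-5-ene-1,3-diol | OCC[C@@](CO)(CC=C)O | intermediate
22 | 2-[(4R)-4-allyl-2,2-dimethyl-1,3-dioxolan-4-yl]ethanol | OCC[C@]1(CC=C)COC(C)(C)O1 | intermediate
23 | (4R)-4-allyl-4-(2-iodoethyl)-2,2-dimethyl-1,3-dioxolane | ICC[C@]1(CC=C)COC(C)(C)O1 | intermediate
24 | alkyllithium from 23 (Li in place of I) | [Li]CC[C@]1(CC=C)COC(C)(C)O1 | intermediate (not isolated)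
25 | alkylcerium dichloride from 24 | Cl[Ce](Cl)CC[C@]1(CC=C)COC(C)(C)O1 | intermediate (not isolated)
26 | 9-hydroxy-6β-(triethylsilyloxy)-4,4,8,10-tetramethyl-9-{2-[(4S)-4-allyl-2,2-dimethyl-1,3-dioxolan-4-yl]ethyl}decal-7-ene, C9 epimers | CC1=C[C@@H](O[Si](CC)(CC)CC)[C@H]2C(C)(C)CCC[C@]2(C)C1(O)CC[C@]3(CC=C)COC(C)(C)O3 | intermediate
27 | 6β-(triethylsilyloxy)-4,4,8,10-tetramethyl-9-{2-[(4S)-4-allyl-2,2-dimethyl-1,3-dioxolan-4-yl]ethyl}decal-8-en-7-one | CC1=C(CC[C@]3(CC=C)COC(C)(C)O3)[C@@]2(C)CCCC(C)(C)[C@@H]2[C@H](O[Si](CC)(CC)CC)C1=O | intermediate
28 | as 27 with 2,3-dihydroxypropyl in place of allyl, carbinol epimers | CC1=C(CC[C@]3(CC(O)CO)COC(C)(C)O3)[C@@]2(C)CCCC(C)(C)[C@@H]2[C@H](O[Si](CC)(CC)CC)C1=O | intermediate (not isolated)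
29 | as 27 with 2-oxoethyl in place of allyl (C15 aldehyde) | CC1=C(CC[C@]3(CC=O)COC(C)(C)O3)[C@@]2(C)CCCC(C)(C)[C@@H]2[C@H](O[Si](CC)(CC)CC)C1=O | intermediate
30 | as 27 with carboxymethyl in place of allyl (C15 acid) | CC1=C(CC[C@]3(CC(O)=O)COC(C)(C)O3)[C@@]2(C)CCCC(C)(C)[C@@H]2[C@H](O[Si](CC)(CC)CC)C1=O | intermediate
31 | (6β,13S)-6,13,16-trihydroxy-7-oxolabd-8-en-15-oic acid | CC1=C(CC[C@@](O)(CO)CC(O)=O)[C@@]2(C)CCCC(C)(C)[C@@H]2[C@H](O)C1=O | intermediate (not isolated)
32 | CNP0324736.2, (6β,13S)-6,13-dihydroxy-7-oxolabd-8-en-15,16-olide | CC1=C(CC[C@@]2(O)COC(=O)C2)[C@@]2(C)CCCC(C)(C)[C@@H]2[C@H](O)C1=O | target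

## Step count and least certain steps

Total: 20 steps. Longest linear sequence: 15 steps (steps 1–10 and 16–20, from 1 to 32). The side-chain branch from 16 contributes 5 steps (11–15) before the union.

Step 4 (key step). What may go wrong: quenching of the tertiary radical before it cyclises (simple reduction of the isopropenyl group), hydrogen-atom transfer to the vinyl ketone, intermolecular radical addition leading to oligomers, or retro-Claisen opening of the β-diketone by the alcohol solvent. Fallback: make the same C3–C4 bond by halogen abstraction instead of hydrogen-atom transfer. Setting out from 8, HBr in AcOH at 0 °C adds in the Markovnikov sense to the isopropenyl group, giving the tertiary bromide F1; any β-bromo ketone formed at the vinyl ketone is returned to the enone by Et3N on work-up. Slow addition of Bu3SnH/AIBN in benzene at 80 °C then generates the same C4 radical, which closes 6-endo to give 9, where the route is rejoined.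

Step 7. What may go wrong: 1,2-acyl migration of the C1 radical onto the neighbouring C9 carbonyl (Dowd–Beckwith-type ring reorganisation), or stannyl-radical attack on the enone. Fallback: remove the C1 oxygen without a radical at C1. Setting out from 9, KN(SiMe3)2/PhNTf2 at −78 °C (kinetic deprotonation at C2) gives the C1 enol triflate F2. Pd(OAc)2/PPh3 with Bu3N/HCO2H reduces it to the Δ1 alkene F3. Diimide (from TsNHNH2/NaOAc) then saturates the cis-disubstituted C1=C2 bond in preference to the trisubstituted enone alkene, which gives 12.

Step 8. What may go wrong: slow hydrogen abstraction at the shielded C6, competing oxidation of the C17 methyl group, or Weitz–Scheffer epoxidation of the ene-dione by the peroxide anion. Fallback: oxidise the extended enol ether instead of the C–H bond. Setting out from 12, t-BuMe2SiOTf/Et3N gives the silyl dienol ether F4. m-CPBA attacks its terminal C6=C7 bond (vinylogous Rubottom oxidation) to give the 6-hydroxy enone F5 of either configuration. Dess–Martin oxidation then gives 13.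

Step 16. What may go wrong: no addition because of steric shielding by C10 and the C8 methyl group, with γ-deprotonation at C6 taking over, or loss of the organometallic by cyclisation onto its own alkene if the temperature rises. Fallback: form C9–C11 at an sp2 carbon by cross-coupling and bring in the oxygens afterwards. This detour replaces steps 8 to 10 as well.
- Setting out from 12, KN(SiMe3)2/PhNTf2 gives by γ-deprotonation the dienyl triflate F6.
- 24 is trapped with B-methoxy-9-borabicyclo[3.3.1]nonane and coupled with F6 (PdCl2(dppf), K3PO4, Suzuki–Miyaura coupling) to the ring-B diene F7.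
- Singlet oxygen (O2, tetraphenylporphyrin, light) adds across C6 and C9 from the α face to the endoperoxide F8.
- Et3N removes the only bridgehead hydrogen (Kornblum–DeLaMare rearrangement) to give the 9-hydroxy-7-en-6-one F9.
- Luche reduction from the α face gives the 6β,9-diol F10.
- Et3SiOTf at −78 °C silylates only its secondary hydroxyl, which gives 26.

Step 17. What may go wrong: ionisation and dehydration of the tertiary allylic alcohol to dienes, slow chromate transfer to C7 beside the 6β-silyloxy group, or loss of the silyl ether under the acidic chromium reagent followed by oxidation at C6. Fallback: separate transposition from oxidation. Setting out from 26, catalytic Ph3SiOReO3 in Et2O at 0 °C shifts the hydroxyl 1,3 to the secondary C7 alcohol F11, favoured because the tetrasubstituted C8=C9 bond forms. Dess–Martin oxidation then gives 27.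

## Further compounds

F1 | step 4 | 6-acryloyl-5-(2-bromopropan-2-yl)-2,6-dimethylcyclohex-2-enone, tertiary bromide of 8 | CC1=CC[C@@H](C(C)(C)Br)[C@](C)(C(=O)C=C)C1=O
F2 | step 7 | C1 enol triflate of 9 (C1=C2) | CC1=CC[C@H]2C(C)(C)CC=C(OS(=O)(=O)C(F)(F)F)[C@]2(C)C1=O
F3 | step 7 | 4,4,8,10-tetramethyldecala-1,7-dien-9-one | CC1=CC[C@H]2C(C)(C)CC=C[C@]2(C)C1=O
F4 | step 8 | 9-(tert-butyldimethylsilyloxy)-4,4,8,10-tetramethyldecala-6,8-diene | CC1=C(O[Si](C)(C)C(C)(C)C)[C@@]2(C)CCCC(C)(C)[C@@H]2C=C1
F5 | step 8 | 6-hydroxy-4,4,8,10-tetramethyldecal-7-en-9-one, C6 epimers | CC1=CC(O)[C@H]2C(C)(C)CCC[C@]2(C)C1=O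
F6 | step 16 | 4,4,8,10-tetramethyldecala-6,8-dien-9-yl triflate | CC1=C(OS(=O)(=O)C(F)(F)F)[C@@]2(C)CCCC(C)(C)[C@@H]2C=C1
F7 | step 16 | 9-{2-[4-allyl-2,2-dimethyl-1,3-dioxolan-4-yl]ethyl}-4,4,8,10-tetramethyldecala-6,8-diene | CC1=C(CC[C@]3(CC=C)COC(C)(C)O3)[C@@]2(C)CCCC(C)(C)[C@@H]2C=C1
F8 | step 16 | 6α,9α-epidioxy-7-ene endoperoxide of F7 | CC1=C[C@@H]2OO[C@@]1(CC[C@]3(CC=C)COC(C)(C)O3)[C@@]4(C)CCCC(C)(C)[C@H]24
F9 | step 16 | 9α-hydroxy-9-(side chain)-4,4,8,10-tetramethyldecal-7-en-6-one | CC1=CC(=O)[C@H]2C(C)(C)CCC[C@]2(C)[C@@]1(O)CC[C@]3(CC=C)COC(C)(C)O3
F10 | step 16 | 6β,9α-dihydroxy-9-(side chain)-4,4,8,10-tetramethyldecal-7-ene | CC1=C[C@@H](O)[C@H]2C(C)(C)CCC[C@]2(C)[C@@]1(O)CC[C@]3(CC=C)COC(C)(C)O3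
F11 | step 17 | 7-hydroxy-6β-(triethylsilyloxy)-9-(side chain)-4,4,8,10-tetramethyldecal-8-ene, C7 epimers | CC1=C(CC[C@]3(CC=C)COC(C)(C)O3)[C@@]2(C)CCCC(C)(C)[C@@H]2[C@H](O[Si](CC)(CC)CC)C1O
A1 | alternative 1 | bis(triethylsilyl) ether of the target | CC1=C(CC[C@@]2(O[Si](CC)(CC)CC)COC(=O)C2)[C@@]2(C)CCCC(C)(C)[C@@H]2[C@H](O[Si](CC)(CC)CC)C1=O
A2 | alternative 1 | 3-(triethylsilyloxy)oxetan-3-yl precursor with 6β-silyloxy enone | CC1=C(CCC2(O[Si](CC)(CC)CC)COC2)[C@@]2(C)CCCC(C)(C)[C@@H]2[C@H](O[Si](CC)(CC)CC)C1=O
A3 | alternative 1 | oxetan-3-one | O=C1COC1
A4 | alternative 2 | sclareol oxide (8α,13-epoxy-14,15-dinorlabd-12-ene) | CC1=CC[C@@H]2[C@@]3(C)CCCC(C)(C)[C@@H]3CC[C@@]2(C)O1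
A5 | alternative 2 | (5E,9E)-farnesylacetone | CC(=O)CC/C=C(\C)CC/C=C(\C)CCC=C(C)C
A6 | alternative 3 | 6-(methoxymethoxy)-4,4,10-trimethyloctal-5-en-7-one | O=C1CC[C@@]2(C)CCCC(C)(C)C2=C1OCOC
A7 | alternative 3 | 2-[4-(methoxymethoxy)-3-oxobutyl]-2,6,6-trimethylcyclohexanone | COCOCC(=O)CC[C@@]1(C)CCCC(C)(C)C1=O
A8 | alternative 3 | 2,2,6-trimethylcyclohexanone | CC1CCCC(C)(C)C1=O
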